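(The rate constants belong to no real substance; no experiment stands behind them.)

The complex with three exchanged is the product I have to count, and I doubt that the order of addition matters much for it.

in all of them: scavenger 1.00 equiv; time 15 min
- theta: starting complex 0.26 M; incoming ligand 1.20 equiv (fed, over 6.0 min); all else is in the flask from the start; the feed brings no volume worth counting
- delta: starting complex 0.26 M (in portions, 2, over 6.0 min); incoming ligand 1.20 equiv; first portion at the start, last at 6.0 min
- zeta: starting complex 0.26 M; incoming ligand 1.20 equiv; everything together at the start
- epsilon: starting complex 0.26 M (fed, over 6.0 min); incoming ligand 1.20 equiv; all else is in the flask from the start; the feed brings no volume worth counting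

    starting complex + incoming ligand ⇌ leaving ligand + complex with one exchanged (K1 = 0.51, k1 = 0.38 L mol⁻¹ s⁻¹)
    complex with one exchanged + incoming ligand ⇌ leaving ligand + complex with two exchanged (K2 = 0.095, k2 = 0.17 L mol⁻¹ s⁻¹)
    complex with two exchanged + incoming ligand ⇌ leaving ligand + complex with three exchanged (K3 = 0.42, k3 = 0.081 L mol⁻¹ s⁻¹)
    leaving ligand + incoming ligand ⇌ idle adduct, settled at all times (K4 = 6.4 L mol⁻¹)
    scavenger + leaving ligand → scavenged by-product (k5 = 1.2 L mol⁻¹ s⁻¹)

- the flask with the highest amount of complex with three exchanged, in percent of the starting complex charged ("all alike" if they lie within 1.5 percentage points) (theta / delta / zeta / epsilon / all alike)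
- final complex with three exchanged, as a percentage of the starting complex charged, in theta
- final complex with three exchanged, as a percentage of the starting complex charged, in delta
- final complex with three exchanged, as a percentage of the starting complex charged, in zeta
- final complex with three exchanged, as a percentage of the starting complex charged, in epsilon

- leaving ligand is meant together with its idle adduct
- run time (theta): 15 min

Each exchange frees one leaving ligand, and the scavenger removes it for good. So I count the exchange budget, the mean number of exchanges per complex that this drain can pay for, which is the smaller of the charges of incoming ligand and scavenger in equivalents: 1.00 equiv. Here the scavenger is the limiting reagent, its charge being smaller than that of incoming ligand.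

But a mean doesn't give the share on the top rung. If the exchanges stand at balance, the ratio [incoming ligand]/[leaving ligand] sets every rung, and a mean of one exchange requires [complex with two exchanged] + 2[complex with three exchanged] = [starting complex]. Ignoring the complex with two exchanged is crude, so I put it back and repeat:

ratio: 2.91, then 2.45, then 2.60

Another objection: leaving ligand that stays free is exchange the scavenger never paid for. The spare incoming ligand, 0.0520 M, divides by that ratio, which leaves about 0.0145 M of leaving ligand, adduct ignored. That adds 0.0556 to the mean. Correcting once:

ratio: 2.75
complex with three exchanged: 13.3%

Is there time for balance? In zeta, as charged, the forward half-life of complex with two exchanged by the third exchange is 0.46 min. With incoming ligand down to its part of the spare amount, the rest of which stands as leaving ligand, this forward half-life stretches to 3.74 min, shorter than the 9.00 min that follow the feeds. So I commit to about 13.3% in theta, delta, zeta and epsilon alike, with no winner.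

The forecast gives 8% for theta, 11% for delta, 10% for zeta and 13% for epsilon, and it names epsilon: “Feeding the complex into excess ligand should favour deep exchange most”. On the winner, and on the levels in theta, delta and zeta, I differ from it.

The simulation gives 12.7%, 13.4%, 13.0% and 13.1% in that order, a spread of 0.70 percentage points, smaller than the margin, so the answer is all alike.

At 15.0 min in epsilon, the forward half-life of complex with one exchanged by the second exchange is 2.0 min, far shorter than the 160 h of free leaving ligand by the scavenger, which stands at 0% of its charge. The mean exchange in epsilon reads 1.06, above the budget of 1.00 equiv.

With 0.300 equiv of incoming ligand in the epsilon recipe, the budget becomes 0.300 equiv, now set by the incoming ligand, and 70.0% of the scavenger should remain. The computed flask shows a mean of 0.300, scavenger at 70.0%, and 0.859% of complex with three exchanged.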